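## Retrosynthetic overview
1. Target ⇐ hydrogenolysis of seven benzyl ethers ⇐ ionic C4 deoxygenation with loss of boron ⇐ double O-acylation (O7, O3') of a tricyclic flavan-3,4-diol 4,5-O-phenylboronate.
2. Key disconnection: C4–C4a, O1–C2 and the O4–B–O5 bridge are cut together. This gives phloroglucinol, PhB(OH)2 and a (2R,3S)-trans-epoxy aldehyde, joined in a three-component formal [3+3] annulation that forms two rings in one flask.
3. The boracycle does three jobs. It templates the C–C bond, it hides O5 and O4 so that only O7 and O3' are free phenols, and it is the leaving group that turns C4 into CH2.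
4. Epoxy aldehyde ⇐ organocatalytic epoxidation of the enal (sets C3 and, after inversion, C2) ⇐ Wittig reaction on 4-benzyloxy-3-hydroxybenzaldehyde.
5. Ring order: rings A, B and both galloyl rings are bought. The 1,3,2-dioxaborinine ring forms first and pyran ring C second, in the same operation. The boracycle is removed in the penultimate step.

Assumption: the epoxidation catalyst follows its usual steric model (peroxide attacks anti to the CAr2(OTMS) group), so the (R)-catalyst is taken to give (2R,3S)-4 (both catalyst enantiomers are commercial); C4 of 7, 8 and 11 is drawn without configuration because both epimers converge in step 5.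

## Route

Step 1
Reactants: 1 4-(benzyloxy)-3-hydroxybenzaldehyde; 2 (triphenylphosphoranylidene)acetaldehyde
Product: 3 (E)-3-[4-(benzyloxy)-3-hydroxyphenyl]prop-2-enal
Conditions: 2 (1.15 equiv), toluene, 80 °C, 12 h
Reagents that add atoms: none
Why: Wittig olefination with a stabilised formyl ylide is E-selective and tolerates the free phenol, because the ylide is too weakly basic to deprotonate it.

Step 2
Reactants: 3 (E)-3-[4-(benzyloxy)-3-hydroxyphenyl]prop-2-enal
Product: 4 (2R,3S)-3-[4-(benzyloxy)-3-hydroxyphenyl]oxirane-2-carbaldehyde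
Conditions: (R)-2-{bis[3,5-bis(trifluoromethyl)phenyl](trimethylsilyloxy)methyl}pyrrolidine (10 mol %), 35% aq H2O2 (1.3 equiv), CH2Cl2, 0 °C → rt; water wash, short pad of Et3N-deactivated SiO2
Reagents that add atoms: hydrogen peroxide, OO
Why: In this Jørgensen-type iminium–enamine epoxidation (an organocatalytic Weitz–Scheffer reaction), hydroperoxide adds to C-β of the E-iminium ion on the face away from the CAr2(OTMS) group and the enamine then closes onto oxygen, which sets both stereocentres as the trans (2R,3S) epoxide, while the formyl group keeps the p-alkoxyaryl epoxide isolable just as the ester does in aryl glycidates.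

Step 3
Reactants: 4 (2R,3S)-3-[4-(benzyloxy)-3-hydroxyphenyl]oxirane-2-carbaldehyde; 5 phloroglucinol; 6 phenylboronic acid
Product: 8 (2R,3S)-4'-O-benzylleucocyanidin 4,5-O-phenylboronate (C4 epimers), via epoxy-benzodioxaborinine 7 (not isolated)
Conditions: 5 (1.0 equiv), 6 (1.05 equiv), 4 Å MS, toluene–THF 4:1, rt, 1 h; then 4 (1.0 equiv), EtCO2H (20 mol %), 0.05 M, rt → 45 °C; filter, concentrate, precipitate with heptane
Reagents that add atoms: none
Why: Proposed new method: the mixed phenylboronate of 5 binds the formyl oxygen of 4 and delivers the ortho carbon through a six-membered transition state (closest known reaction type: the Nagata-type PhB(OH)2-mediated ortho-hydroxyalkylation of electron-rich phenols with aldehydes, which gives isolable 2-phenyl-4H-1,3,2-benzodioxaborins), so the first ring (boracycle 7) ties up O5 and O4, after which the second ortho OH, the only nucleophile within reach, opens the boron-activated epoxide 6-endo at the p-benzyloxybenzylic carbon with inversion (S to R, the known aryl-directed 6-endo epoxide opening by phenols) and closes ring C as the 2,3-trans isomer, with C3 carried over unchanged from 4 and the new C4 centre irrelevant because step 5 erases it.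

Step 4
Reactants: 8 (2R,3S)-4'-O-benzylleucocyanidin 4,5-O-phenylboronate; 9 3,4,5-tris(benzyloxy)benzoic acid
Product: 11 7,3'-bis-O-[3,4,5-tris(benzyloxy)benzoyl] derivative of 8, via tri-O-benzylgalloyl chloride 10 (not isolated)
Conditions: 9 (2.1 equiv), (COCl)2 (2.5 equiv), DMF (cat.), CH2Cl2, rt, evaporate; then 8, iPr2NEt (2.5 equiv), CH2Cl2, −20 → 0 °C
Reagents that add atoms: oxalyl chloride, O=C(Cl)C(=O)Cl (supplies only the Cl of intermediate 10; no atom of it remains in 11)
Why: In this anhydrous Schotten–Baumann-type O-acylation only the two free phenols (O7 and O3') react, because O5 and O4 are locked in the boronate and the hindered, far less acidic secondary 3-OH does not react with this electron-rich aroyl chloride when no nucleophilic catalyst such as DMAP is present.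

Step 5
Reactants: 11 7,3'-bis-O-[3,4,5-tris(benzyloxy)benzoyl] derivative of 8
Product: 12 (2R,3S)-4'-O-benzyl-7,3'-bis-O-[3,4,5-tris(benzyloxy)benzoyl]catechin
Conditions: Et3SiH (5 equiv), CF3CO2H (3 equiv), CH2Cl2, −30 → 0 °C; pH 7 buffer work-up
Reagents that add atoms: none
Why: In this ionic hydrogenation (Kursanov–Parnes type, known for the reductive opening of benzodioxaborins to ortho-alkylphenols and for the C4 reduction of flavan-3,4-diols), protonation of the benzylic O4–B linkage gives a C4 cation stabilised by the ortho oxygens O1 and O5, silane traps it as CH2 and the aryl O–B bond hydrolyses on work-up, while dilute acid at low temperature leaves the less easily ionised C2–O1 bond, the esters, the benzyl ethers and both stereocentres untouched.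

Step 6
Reactants: 12 (2R,3S)-4'-O-benzyl-7,3'-bis-O-[3,4,5-tris(benzyloxy)benzoyl]catechin
Product: 13 catechin 7,3'-di-O-gallate
Conditions: H2 (1 atm), Pd(OH)2/C (20 wt %), THF–EtOAc 1:1, rt; filter, Sephadex LH-20
Reagents that add atoms: none
Why: Catalytic hydrogenolysis cleaves all seven O-benzyl ethers under neutral aprotic conditions that spare the aryl gallate esters, avoid 3'→4' acyl migration and, as in the usual final debenzylation of benzyl-protected catechin gallates, do not cleave the C2–O1 bond or touch C2 or C3.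

## Compound list
1 | 4-(benzyloxy)-3-hydroxybenzaldehyde | O=Cc1ccc(OCc2ccccc2)c(O)c1 | starting material
2 | (triphenylphosphoranylidene)acetaldehyde | O=CC=P(c1ccccc1)(c1ccccc1)c1ccccc1 | starting material
3 | (E)-3-[4-(benzyloxy)-3-hydroxyphenyl]prop-2-enal | O=C/C=C/c1ccc(OCc2ccccc2)c(O)c1 | intermediate
4 | (2R,3S)-3-[4-(benzyloxy)-3-hydroxyphenyl]oxirane-2-carbaldehyde (trans) | O=C[C@@H]1O[C@H]1c1ccc(OCc2ccccc2)c(O)c1 | intermediate
5 | phloroglucinol (benzene-1,3,5-triol, anhydrous) | Oc1cc(O)cc(O)c1 | starting material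
6 | phenylboronic acid | OB(O)c1ccccc1 | starting material
7 | 4-{(2S,3S)-3-[4-(benzyloxy)-3-hydroxyphenyl]oxiran-2-yl}-2-phenyl-4H-1,3,2-benzodioxaborinine-5,7-diol (both C4 epimers) | Oc1cc(O)c2c(c1)OB(c1ccccc1)OC2[C@@H]1O[C@H]1c1ccc(OCc2ccccc2)c(O)c1 | intermediate
8 | (2R,3S)-2-[4-(benzyloxy)-3-hydroxyphenyl]-3,7-dihydroxychromane-4,5-diyl phenylboronate (O4 and O5 bridged by B–Ph in a six-membered ring peri-fused to rings A and C; 2,3-trans; free OH at C3, C7 and C3'; both C4 epimers) | Oc1cc2OB(c3ccccc3)OC4c2c(c1)O[C@H](c1ccc(OCc2ccccc2)c(O)c1)[C@H]4O | intermediate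
9 | 3,4,5-tris(benzyloxy)benzoic acid | OC(=O)c1cc(OCc2ccccc2)c(OCc2ccccc2)c(OCc2ccccc2)c1 | starting material
10 | 3,4,5-tris(benzyloxy)benzoyl chloride | ClC(=O)c1cc(OCc2ccccc2)c(OCc2ccccc2)c(OCc2ccccc2)c1 | intermediate
11 | 7,3'-bis-O-[3,4,5-tris(benzyloxy)benzoyl] derivative of 8 (2R,3S; free 3-OH; both C4 epimers) | O=C(Oc1cc2OB(c3ccccc3)OC4c2c(c1)O[C@H](c1ccc(OCc2ccccc2)c(OC(=O)c2cc(OCc3ccccc3)c(OCc3ccccc3)c(OCc3ccccc3)c2)c1)[C@H]4O)c1cc(OCc2ccccc2)c(OCc2ccccc2)c(OCc2ccccc2)c1 | intermediate
12 | (2R,3S)-4'-O-benzyl-7,3'-bis-O-[3,4,5-tris(benzyloxy)benzoyl]catechin (free 3-OH and 5-OH) | O=C(Oc1cc(O)c2c(c1)O[C@H](c1ccc(OCc3ccccc3)c(OC(=O)c3cc(OCc4ccccc4)c(OCc4ccccc4)c(OCc4ccccc4)c3)c1)[C@@H](O)C2)c1cc(OCc2ccccc2)c(OCc2ccccc2)c(OCc2ccccc2)c1 | intermediate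
13 | (2R,3S)-catechin 7,3'-di-O-gallate | O=C(Oc1cc(O)c2c(c1)O[C@H](c1ccc(O)c(OC(=O)c3cc(O)c(O)c(O)c3)c1)[C@@H](O)C2)c1cc(O)c(O)c(O)c1 | target

## Step count and risks
Total steps: 6 (acid chloride 10 is made and consumed in the flask of step 4).
Longest linear sequence: 6 (1 → 3 → 4 → 8 → 11 → 12 → 13).

**Most likely to fail, first: step 3.**
- Failure modes:
  - The acid or Lewis acid may ionise the aryl epoxide before the C–C bond forms, leading to Meinwald rearrangement or C-arylation at the benzylic carbon.
  - Phloroglucinol may be alkylated twice.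
  - Boron may migrate to the O3/O4 pair.
- The fallback sets out from 4 and 5 and comes back at 8.
- It gives up electrophile templating and activates the nucleophile instead. The phloroglucinol monoanion (NaHCO3–Na2CO3 buffer, pH about 9, H2O–THF, 0 °C) adds through carbon to the aldehyde in a Lederer–Manasse-type hydroxyalkylation.
- The neighbouring phenoxide then opens the epoxide, which is not ionised under base, by SN2 attack at the benzylic carbon. This gives (2R,3S)-4'-O-benzylleucocyanidin F1.
- After a neutral extraction this labile tetrol is capped at once with 6 (MgSO4, THF, rt) to give 8.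

**Second: step 5.**
- Failure modes:
  - The acid may also open or epimerise the C2–O1 bond.
  - A hydride shift from C3 may occur.
- The fallback sets out from 11 and comes back at 12.
- It replaces hydride capture by sulfur capture followed by desulfurisation, as in classical proanthocyanidin thiolysis. Phenylmethanethiol in CH2Cl2–AcOH at rt traps the C4 cation under much weaker acid and releases boron.
- This gives (2R,3R)-4-(benzylsulfanyl)-4'-O-benzyl-7,3'-bis-O-[3,4,5-tris(benzyloxy)benzoyl]catechin F2, mainly the 3,4-trans isomer.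
- Neutral Raney Ni in THF–EtOH then cuts the C4–S bond to give 12. Any O-benzyl loss at this point does no harm, because step 6 removes all benzyl groups.

**Third: step 2.**
- Failure modes:
  - The donor-substituted enal forms a weakly electrophilic iminium ion.
  - The free phenol and the fragile epoxide may oligomerise.
- The fallback sets out from 1 and comes back at 4, replacing steps 1 and 2.
- Darzens condensation of 1 with methyl chloroacetate (NaOMe, 2.2 equiv, MeOH, −10 °C) gives racemic trans-methyl 3-[4-(benzyloxy)-3-hydroxyphenyl]oxirane-2-carboxylate F3.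
- Lipase from Serratia marcescens (toluene/pH 8 buffer) hydrolyses the (2S,3R) antipode, as in the industrial resolution of the 4-methoxyphenyl glycidate. This leaves methyl (2R,3S)-3-[4-(benzyloxy)-3-hydroxyphenyl]oxirane-2-carboxylate F4.
- iBu2AlH (2.1 equiv, toluene, −78 °C) then reduces F4 to 4.

## Further compounds
F1 | step 3 | (2R,3S)-4'-O-benzylleucocyanidin (both C4 epimers) | Oc1cc(O)c2c(c1)O[C@H](c1ccc(OCc3ccccc3)c(O)c1)[C@@H](O)C2O
F2 | step 5 | (2R,3R)-4-(benzylsulfanyl)-4'-O-benzyl-7,3'-bis-O-[3,4,5-tris(benzyloxy)benzoyl]catechin | O=C(Oc1cc(O)c2c(c1)O[C@H](c1ccc(OCc3ccccc3)c(OC(=O)c3cc(OCc4ccccc4)c(OCc4ccccc4)c(OCc4ccccc4)c3)c1)[C@@H](O)C2SCc1ccccc1)c1cc(OCc2ccccc2)c(OCc2ccccc2)c(OCc2ccccc2)c1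
F3 | step 2 | racemic trans-methyl 3-[4-(benzyloxy)-3-hydroxyphenyl]oxirane-2-carboxylate | COC(=O)[C@@H]1O[C@H]1c1ccc(OCc2ccccc2)c(O)c1.COC(=O)[C@H]1O[C@@H]1c1ccc(OCc2ccccc2)c(O)c1
F4 | step 2 | methyl (2R,3S)-3-[4-(benzyloxy)-3-hydroxyphenyl]oxirane-2-carboxylate | COC(=O)[C@@H]1O[C@H]1c1ccc(OCc2ccccc2)c(O)c1
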